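The 13-membered ring (C2–C10, the ether oxygen, C14–C16; C1 = lactone carbonyl, numbered along the carbocycle) is cut across C6–C7. The β-acyloxy ketone C7(=O)–C6H2–C5H–O(lactone) is treated as a masked alkene: ring-closing metathesis of a diene that already carries the dihydropyranone and tetrahydropyran rings forms C6=C7 in one operation, and the allylic lactone oxygen on C5 then steers a Tsuji–Wacker oxidation to C7. The diene arises by reductive Knoevenagel union (C2–C16) of a 6-vinyl dihydropyranone with a tetrahydropyran aldehyde whose three ring stereocentres are relayed from one carbinol centre through an Achmatowicz sequence.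

Key step: step 16

Numbering used below: C1 lactone carbonyl, C2 enol α-carbon, C3 enol C–OH, C4 CH(propyl), C5 lactone O–CH, C6, C7 ketone, C8 CH(CH3), C9, C10 ether O–CH, C11 CH(OH), C12 CH(CH3), C13, C14 quaternary ether carbon, C15, C16 (bonded to C2).
Remark: 1 and 3 are racemates; from 5 on every compound is a single enantiomer.

**Dihydropyranone fragment (C1–C6)**

Step 1
Reactants: 1 ethyl 3-hydroxypent-4-enoate (racemate); 2 1-iodopropane
Product: 3 ethyl (2R*,3R*)-3-hydroxy-2-propylpent-4-enoate (racemic anti diastereomer)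
Conditions: LiN(i-Pr)2 (2.2 equiv), THF, −78 to −20 °C; then n-PrI, HMPA, −78 to 0 °C
Reagents that add atoms: 1-iodopropane CCCI
Why: Fráter–Seebach alkylation: the chelated lithium alkoxide/enolate dianion should be alkylated on the face opposite the vinyl group of the six-membered chelate, which sets C4 anti to the C5 oxygen, the relative configuration of the later trans-5,6-disubstituted lactone.

Step 2
Reactants: 3 racemic anti hydroxy ester; 4 vinyl acetate
Product: 5 ethyl (2R,3R)-3-acetoxy-2-propylpent-4-enoate
Conditions: Burkholderia cepacia lipase (immobilised), vinyl acetate (3 equiv), t-BuOMe, 35 °C, run to about half conversion; chromatography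
Reagents that add atoms: vinyl acetate CC(=O)OC=C
Why: lipase-catalysed kinetic resolution by transesterification: by the empirical size rule for secondary alcohols (vinyl medium, CH(Pr)CO2Et large) the (3R)-alcohol should be acylated, so the (2R,3R)-enantiomer leaves as the acetate and the (2S,3S)-alcohol stays behind, which fixes the absolute configuration of C4 and C5.

Step 3
Reactants: 5 ethyl (2R,3R)-3-acetoxy-2-propylpent-4-enoate
Product: 6 (5R,6R)-6-ethenyl-4-hydroxy-5-propyl-5,6-dihydro-2H-pyran-2-one
Conditions: LiN(SiMe3)2 (3.2 equiv), THF, −78 to 0 °C; then 1 M HCl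
Reagents that add atoms: none
Why: Dieckmann (intramolecular Claisen) condensation of the acetate enolate onto the ethyl ester closes the β-keto-δ-lactone, which rests as the 4-hydroxy enol; the acetate CH3 should be deprotonated in preference to the tertiary α-CH, so C4 and C5 are not touched.

**Tetrahydropyran fragment (C7–C16)**

Step 4
Reactants: 7 4-benzyl-1,3-oxazolidin-2-one, using the enantiomer that gives the (S) centre at C8 in step 5; 8 (E)-but-2-enoyl chloride
Product: 9 4-benzyl-3-[(E)-but-2-enoyl]-1,3-oxazolidin-2-one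
Conditions: n-BuLi, THF, −78 °C; then 8, −78 to 0 °C
Reagents that add atoms: (E)-but-2-enoyl chloride C/C=C/C(Cl)=O
Why: N-acylation of the lithiated oxazolidinone (acyl substitution); no stereocentre is formed.

Step 5
Reactants: 9 N-crotonyl oxazolidinone; 10 vinylmagnesium bromide
Product: 11 4-benzyl-3-[(S)-3-methylpent-4-enoyl]-1,3-oxazolidin-2-one
Conditions: CuBr·SMe2 (1.5 equiv), CH2=CHMgBr (3 equiv), THF, −78 to −20 °C; aq. NH4Cl
Reagents that add atoms: vinylmagnesium bromide C=C[Mg]Br
Why: auxiliary-controlled conjugate addition of the vinyl cuprate to the magnesium-chelated s-cis N-enoyl imide, on the face opposite the benzyl group, should set the C8 methyl centre as (S) with the chosen enantiomer of 7.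

Step 6
Reactants: 11 conjugate adduct
Product: 13 (S)-3-methylpent-4-enoic acid, via peroxy acid 12 (not isolated)
Conditions: LiOH, H2O2, THF/H2O, 0 °C; then aq. Na2SO3; then HCl
Reagents that add atoms: hydrogen peroxide OO
Why: hydroperoxide cleavage of the exocyclic imide carbonyl (acyl substitution) and sulfite reduction of the peracid free the acid and the auxiliary; the β-stereocentre cannot epimerise.

Step 7
Reactants: 13 (S)-3-methylpent-4-enoic acid; 14 2,4-dimethylfuran
Product: 16 (S)-1-(3,5-dimethylfuran-2-yl)-3-methylpent-4-en-1-one, via mixed trifluoroacetic anhydride 15 (not isolated)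
Conditions: (CF3CO)2O (1.2 equiv), H3PO4 (cat.), MeCN, 0 °C to rt
Reagents that add atoms: 2,4-dimethylfuran Cc1cc(C)co1
Why: Friedel–Crafts acylation of the furan by the mixed anhydride at its only free α-position gives the 2-acyl-3,5-dimethylfuran that holds C10–C14 and both ring methyl groups in masked form.

Step 8
Reactants: 16 furyl ketone
Product: 17 (1S,3S)-1-(3,5-dimethylfuran-2-yl)-3-methylpent-4-en-1-ol
Conditions: RuCl[(S,S)-TsDPEN](p-cymene) (1 mol%), HCO2H/Et3N (5:2), rt
Reagents that add atoms: none
Why: Noyori asymmetric transfer hydrogenation of the heteroaryl ketone: the furan takes the place of the aryl group in the transition state, so the (S,S)-catalyst should deliver the (S)-carbinol (C10), the centre from which C11, C12 and C14 are later relayed.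

Step 9
Reactants: 17 furyl carbinol
Product: 18 (2S)-6-hydroxy-4,6-dimethyl-2-[(2S)-2-methylbut-3-en-1-yl]-2H-pyran-3(6H)-one (both C6 epimers)
Conditions: N-bromosuccinimide (1.05 equiv), NaHCO3, NaOAc, THF/H2O (4:1), 0 °C
Reagents that add atoms: water O
Why: Achmatowicz rearrangement: oxidative opening of the furan to the ene-dione and ring closure through the carbinol oxygen give the pyranone hemiketal with C10 retained, the electron-rich furan reacting far faster than the terminal alkene.

Step 10
Reactants: 18 pyranone hemiketal; 19 tert-butyl[(1-methoxyethenyl)oxy]dimethylsilane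
Product: 20 methyl [(2S,6S)-2,4-dimethyl-6-[(2S)-2-methylbut-3-en-1-yl]-5-oxo-5,6-dihydro-2H-pyran-2-yl]acetate
Conditions: BF3·OEt2 (2 equiv), 19 (3 equiv), CH2Cl2, −78 to −40 °C
Reagents that add atoms: tert-butyl[(1-methoxyethenyl)oxy]dimethylsilane C=C(OC)O[Si](C)(C)C(C)(C)C
Why: ionisation of the tertiary hemiketal and Mukaiyama-type addition of the ketene silyl acetal to the cyclic oxocarbenium ion (C-glycosylation of an Achmatowicz pyranone) should occur on the face opposite the C10 side chain, which sets the quaternary C14 with its CH2 arm trans to C9.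

Step 11
Reactants: 20 enone ester
Product: 22 methyl [(2R,4S,6S)-2,4-dimethyl-6-[(2S)-2-methylbut-3-en-1-yl]-5-oxooxan-2-yl]acetate, via silyl enol ether 21 (not isolated)
Conditions: [(Ph3P)CuH]6 (5 mol%), PhMe2SiH (1.5 equiv), toluene, rt; then 1 M HCl, THF; then DBU (0.2 equiv), CH2Cl2, rt
Reagents that add atoms: none
Why: copper hydride conjugate reduction, selective for the enone over the terminal alkene and the ester, followed by mild equilibration of the α-methyl ketone, should leave the C12 methyl equatorial and cis to the C10 side chain, because the other epimer suffers a 1,3-diaxial clash with the axial CH2CO2Me group on C14.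

Step 12
Reactants: 22 saturated ketone
Product: 23 methyl [(2R,4S,5S,6S)-5-hydroxy-2,4-dimethyl-6-[(2S)-2-methylbut-3-en-1-yl]oxan-2-yl]acetate
Conditions: LiBH(s-Bu)3, THF, −78 °C; aq. NH4Cl
Reagents that add atoms: none
Why: substrate-controlled ketone reduction: the bulky hydride should attack the C11 ketone from the equatorial direction between its two equatorial neighbours, giving the axial alcohol cis to both.

Step 13
Reactants: 23 axial alcohol
Product: 24 methyl [(2R,4S,5S,6S)-5-(tert-butyldimethylsilyloxy)-2,4-dimethyl-6-[(2S)-2-methylbut-3-en-1-yl]oxan-2-yl]acetate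
Conditions: t-BuMe2SiOTf, 2,6-lutidine, CH2Cl2, 0 °C
Reagents that add atoms: tert-butyldimethylsilyl triflate CC(C)(C)[Si](C)(C)OS(=O)(=O)C(F)(F)F
Why: silyl ether formation on the hindered axial alcohol, which keeps this hydroxyl from adding to the palladium-bound alkene in step 17.

Step 14
Reactants: 24 silyl ether ester
Product: 25 [(2R,4S,5S,6S)-5-(tert-butyldimethylsilyloxy)-2,4-dimethyl-6-[(2S)-2-methylbut-3-en-1-yl]oxan-2-yl]acetaldehyde
Conditions: i-Bu2AlH (1.1 equiv), CH2Cl2, −78 °C; Rochelle salt
Reagents that add atoms: none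
Why: partial ester reduction through the tetrahedral aluminium hemiacetal, stable at −78 °C, gives the C16 aldehyde without touching the silyl ether or the alkene.

**Union and end game**

Step 15
Reactants: 25 tetrahydropyran aldehyde; 6 vinyl dihydropyranone
Product: 27 (5R,6R)-3-{2-[(2S,4S,5S,6S)-5-(tert-butyldimethylsilyloxy)-2,4-dimethyl-6-[(2S)-2-methylbut-3-en-1-yl]oxan-2-yl]ethyl}-6-ethenyl-4-hydroxy-5-propyl-5,6-dihydro-2H-pyran-2-one, via Knoevenagel alkylidene 26 (not isolated)
Conditions: L-proline (20 mol%), diethyl 2,6-dimethyl-1,4-dihydropyridine-3,5-dicarboxylate (1.1 equiv), CH2Cl2, rt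
Reagents that add atoms: none
Why: organocatalytic reductive Knoevenagel alkylation: the acidic C2–H of the hydroxypyranone condenses with the aldehyde and the alkylidene-1,3-dicarbonyl is reduced at once by hydride transfer from the dihydropyridine, which forms the C2–C16 bond by C-alkylation only and creates no stereocentre.

Step 16
Reactants: 27 seco diene
Product: 28 macrocyclic C6=C7 alkene (11-O-silyl, E/Z mixture)
Conditions: second-generation Grubbs catalyst RuCl2(=CHPh)(PCy3)(H2IMes) (10 mol%), toluene, 1 mM, 80 °C
Reagents that add atoms: none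
Why: The ruthenium benzylidene should exchange onto the less hindered C7 vinyl group, and the new alkylidene adds across the C6 vinyl group through a ruthenacyclobutane that collapses to the ring alkene and ethene, whose loss drives the reaction. The closest known reaction type is macrocyclic ring-closing olefin metathesis of an α,ω-diene with allylic branching on both sides. One ring is closed, the 13-membered ring, by end-to-end macrocyclisation in the endo mode (both alkene carbons, C6 and C7, end up in the ring), with the dihydropyranone and tetrahydropyran rings already in place. No stereocentre is created, and the alkene geometry does not matter because step 17 turns C6 into CH2 and C7 into C=O for either isomer. The selectivity needed is ring closure over oligomerisation and inertness of the third C=C: high dilution and the two preformed rings, which limit the freedom of the tether, favour closure, and the tetrasubstituted enol C2=C3 is not a metathesis substrate.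

Step 17
Reactants: 28 macrocyclic alkene
Product: 29 11-O-(tert-butyldimethylsilyl) derivative of the target
Conditions: PdCl2 (20 mol%), CuCl (1 equiv), O2 (1 atm), DMF/H2O (7:1), 50 °C
Reagents that add atoms: water O
Why: Tsuji–Wacker oxidation of an internal allylic ester: hydroxypalladation should place oxygen on C7, the alkene carbon remote from the electron-withdrawing lactone oxygen on C5, so both alkene isomers converge on the β-acyloxy ketone with C6 as CH2, and C8 is not involved.

Step 18
Reactants: 29 silyl-protected ketone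
Product: 30 target
Conditions: HF·pyridine, THF, 0 °C to rt
Reagents that add atoms: none
Why: fluoride-mediated silyl ether cleavage under weakly acidic conditions, which avoid base-induced β-elimination of the lactone oxygen and epimerisation at C8.

**Compound list**

1 | ethyl 3-hydroxypent-4-enoate (racemate) | C=CC(O)CC(=O)OCC | starting material
2 | 1-iodopropane | CCCI | starting material
3 | ethyl (2R*,3R*)-3-hydroxy-2-propylpent-4-enoate (racemate, both enantiomers written) | CCC[C@@H](C(=O)OCC)[C@H](O)C=C.CCC[C@H](C(=O)OCC)[C@@H](O)C=C | intermediate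
4 | vinyl acetate | CC(=O)OC=C | starting material
5 | ethyl (2R,3R)-3-acetoxy-2-propylpent-4-enoate | CCC[C@@H](C(=O)OCC)[C@H](OC(C)=O)C=C | intermediate
6 | (5R,6R)-6-ethenyl-4-hydroxy-5-propyl-5,6-dihydro-2H-pyran-2-one | CCC[C@H]1C(O)=CC(=O)O[C@@H]1C=C | intermediate
7 | 4-benzyl-1,3-oxazolidin-2-one (enantiopure; auxiliary drawn without its configuration in 7, 9 and 11) | O=C1OCC(Cc2ccccc2)N1 | starting material
8 | (E)-but-2-enoyl chloride | C/C=C/C(Cl)=O | starting material
9 | 4-benzyl-3-[(E)-but-2-enoyl]-1,3-oxazolidin-2-one | C/C=C/C(=O)N1C(=O)OCC1Cc1ccccc1 | intermediate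
10 | vinylmagnesium bromide | C=C[Mg]Br | starting material
11 | 4-benzyl-3-[(S)-3-methylpent-4-enoyl]-1,3-oxazolidin-2-one | C=C[C@@H](C)CC(=O)N1C(=O)OCC1Cc1ccccc1 | intermediate
12 | (S)-3-methylpent-4-eneperoxoic acid | C=C[C@@H](C)CC(=O)OO | intermediate (not isolated)
13 | (S)-3-methylpent-4-enoic acid | C=C[C@@H](C)CC(=O)O | intermediate
14 | 2,4-dimethylfuran | Cc1cc(C)co1 | starting material
15 | (S)-3-methylpent-4-enoic trifluoroacetic anhydride | C=C[C@@H](C)CC(=O)OC(=O)C(F)(F)F | intermediate (not isolated)
16 | (S)-1-(3,5-dimethylfuran-2-yl)-3-methylpent-4-en-1-one | C=C[C@@H](C)CC(=O)c1oc(C)cc1C | intermediate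
17 | (1S,3S)-1-(3,5-dimethylfuran-2-yl)-3-methylpent-4-en-1-ol | C=C[C@@H](C)C[C@H](O)c1oc(C)cc1C | intermediate
18 | (2S)-6-hydroxy-4,6-dimethyl-2-[(2S)-2-methylbut-3-en-1-yl]-2H-pyran-3(6H)-one (both C6 epimers) | C=C[C@@H](C)C[C@@H]1OC(C)(O)C=C(C)C1=O | intermediate
19 | tert-butyl[(1-methoxyethenyl)oxy]dimethylsilane | C=C(OC)O[Si](C)(C)C(C)(C)C | starting material
20 | methyl [(2S,6S)-2,4-dimethyl-6-[(2S)-2-methylbut-3-en-1-yl]-5-oxo-5,6-dihydro-2H-pyran-2-yl]acetate | COC(=O)C[C@@]1(C)C=C(C)C(=O)[C@H](C[C@H](C)C=C)O1 | intermediate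
21 | dimethyl(phenyl)silyl enol ether of 22 (C11–O–Si, C11=C12) | COC(=O)C[C@@]1(C)CC(C)=C(O[Si](C)(C)c2ccccc2)[C@H](C[C@H](C)C=C)O1 | intermediate (not isolated)
22 | methyl [(2R,4S,6S)-2,4-dimethyl-6-[(2S)-2-methylbut-3-en-1-yl]-5-oxooxan-2-yl]acetate | COC(=O)C[C@@]1(C)C[C@H](C)C(=O)[C@H](C[C@H](C)C=C)O1 | intermediate
23 | methyl [(2R,4S,5S,6S)-5-hydroxy-2,4-dimethyl-6-[(2S)-2-methylbut-3-en-1-yl]oxan-2-yl]acetate | COC(=O)C[C@@]1(C)C[C@H](C)[C@H](O)[C@H](C[C@H](C)C=C)O1 | intermediate
24 | methyl [(2R,4S,5S,6S)-5-(tert-butyldimethylsilyloxy)-2,4-dimethyl-6-[(2S)-2-methylbut-3-en-1-yl]oxan-2-yl]acetate | COC(=O)C[C@@]1(C)C[C@H](C)[C@H](O[Si](C)(C)C(C)(C)C)[C@H](C[C@H](C)C=C)O1 | intermediate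
25 | [(2R,4S,5S,6S)-5-(tert-butyldimethylsilyloxy)-2,4-dimethyl-6-[(2S)-2-methylbut-3-en-1-yl]oxan-2-yl]acetaldehyde | O=CC[C@@]1(C)C[C@H](C)[C@H](O[Si](C)(C)C(C)(C)C)[C@H](C[C@H](C)C=C)O1 | intermediate
26 | Knoevenagel alkylidene: (5R,6R)-6-ethenyl-5-propyl-3-[2-(oxan-2-yl)ethylidene]oxane-2,4-dione carrying the substituted oxane of 25 | CCC[C@H]1C(=O)C(=CC[C@@]2(C)C[C@H](C)[C@H](O[Si](C)(C)C(C)(C)C)[C@H](C[C@H](C)C=C)O2)C(=O)O[C@@H]1C=C | intermediate (not isolated)
27 | (5R,6R)-3-{2-[(2S,4S,5S,6S)-5-(tert-butyldimethylsilyloxy)-2,4-dimethyl-6-[(2S)-2-methylbut-3-en-1-yl]oxan-2-yl]ethyl}-6-ethenyl-4-hydroxy-5-propyl-5,6-dihydro-2H-pyran-2-one | CCC[C@H]1C(O)=C(CC[C@@]2(C)C[C@H](C)[C@H](O[Si](C)(C)C(C)(C)C)[C@H](C[C@H](C)C=C)O2)C(=O)O[C@@H]1C=C | intermediate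
28 | 11-O-(tert-butyldimethylsilyl)-7-deoxo-6,7-didehydro derivative of the target (macrocyclic C6=C7 alkene, E/Z mixture) | CCC[C@H]1C(O)=C2CC[C@@]3(C)C[C@H](C)[C@H](O[Si](C)(C)C(C)(C)C)[C@H](C[C@H](C)C=C[C@H]1OC2=O)O3 | intermediate
29 | 11-O-(tert-butyldimethylsilyl) derivative of the target | CCC[C@H]1C(O)=C2CC[C@@]3(C)C[C@H](C)[C@H](O[Si](C)(C)C(C)(C)C)[C@H](C[C@H](C)C(=O)C[C@H]1OC2=O)O3 | intermediate
30 | target | CCC[C@H]1C(O)=C2CC[C@@]3(C)C[C@H](C)[C@H](O)[C@H](C[C@H](C)C(=O)C[C@H]1OC2=O)O3 | target

**Count and risks**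

Total step count: 18. Longest linear sequence: 15 steps (steps 4–18, from 7 to 30); the dihydropyranone branch (steps 1–3) joins at step 15.

Steps most likely to fail:

1. Step 17 (Wacker oxidation). What may go wrong: hydroxypalladation at C6 instead of C7, migration of the double bond towards C8 through palladium hydride species with loss of that stereocentre, or slow turnover at the hindered ring alkene. Fallback without a β-hydride pathway: from 28, oxymercuration with Hg(OAc)2 in THF/H2O should place the hydroxyl on C7 for the same inductive reason and give the organomercurial acetate F1 (not isolated). NaBH4/NaOH reduces it to the C7 secondary alcohol F2 (both epimers). Dess–Martin periodinane with NaHCO3 then oxidises the alcohol, and the route is rejoined at 29.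

2. Step 16 (ring-closing metathesis). What may go wrong: oligomerisation outrunning ring closure, or arrest of the catalyst by chelation of the C6 alkylidene to the acidic enol or the lactone carbonyl. Fallback: from 27, the enol is masked with t-BuMe2SiOTf and Et3N (CH2Cl2, −78 °C) as the 3-O-silyl enol ether F3. The metathesis is run on this non-acidic substrate to give the macrocyclic silyl enol ether F4. The vinylogous silyl ester is then hydrolysed selectively (AcOH, THF/H2O, rt; the alkyl silyl ether on C11 stays), and the route is rejoined at 28.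

3. Step 2 (enzymatic resolution). What may go wrong: slow or poorly selective acyl transfer to the α-branched secondary alcohol. Fallback, resolution before alkylation: from 1, the same lipase and vinyl acetate should acylate the (S)-alcohol of the unbranched substrate to ethyl (S)-3-acetoxypent-4-enoate F5. Acid-catalysed ethanolysis (AcCl cat., EtOH) frees ethyl (S)-3-hydroxypent-4-enoate F6. Alkylation with 2 under the conditions of step 1 gives the single enantiomer ethyl (2R,3R)-3-hydroxy-2-propylpent-4-enoate F7. Ac2O, pyridine and DMAP then give 5.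

Further compounds
F1 | step 17 | 6-(acetoxymercurio)-7-hydroxy adduct of 28 (organomercurial, not isolated) | CCC[C@H]1C(O)=C2CC[C@@]3(C)C[C@H](C)[C@H](O[Si](C)(C)C(C)(C)C)[C@H](C[C@H](C)C(O)C([Hg]OC(C)=O)[C@H]1OC2=O)O3
F2 | step 17 | 11-O-(tert-butyldimethylsilyl)-7-deoxo-7-hydroxy derivative of the target (both C7 epimers) | CCC[C@H]1C(O)=C2CC[C@@]3(C)C[C@H](C)[C@H](O[Si](C)(C)C(C)(C)C)[C@H](C[C@H](C)C(O)C[C@H]1OC2=O)O3
F3 | step 16 | 3-O-(tert-butyldimethylsilyl) enol ether of 27 | CCC[C@H]1C(O[Si](C)(C)C(C)(C)C)=C(CC[C@@]2(C)C[C@H](C)[C@H](O[Si](C)(C)C(C)(C)C)[C@H](C[C@H](C)C=C)O2)C(=O)O[C@@H]1C=C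
F4 | step 16 | 3-O-(tert-butyldimethylsilyl) enol ether of 28 | CCC[C@H]1C(O[Si](C)(C)C(C)(C)C)=C2CC[C@@]3(C)C[C@H](C)[C@H](O[Si](C)(C)C(C)(C)C)[C@H](C[C@H](C)C=C[C@H]1OC2=O)O3
F5 | step 2 | ethyl (S)-3-acetoxypent-4-enoate | C=C[C@@H](OC(C)=O)CC(=O)OCC
F6 | step 2 | ethyl (S)-3-hydroxypent-4-enoate | C=C[C@@H](O)CC(=O)OCC
F7 | step 2 | ethyl (2R,3R)-3-hydroxy-2-propylpent-4-enoate (single enantiomer) | CCC[C@@H](C(=O)OCC)[C@H](O)C=C
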